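I plan from the later readings of this same charge, so I first reckon this flask at its own time.

    target ⇌ isomer of the product (K1 = 0.39, k1 = 0.0032 s⁻¹)
    starting material + dissolved gas → target (k2 = 0.13 M⁻¹ s⁻¹)
    gas phase ⇌ dissolved gas, rate k3*(csat - [dissolved gas]) (k3 = 0.0076 s⁻¹, csat = 1.9 mM)
    dissolved gas ⇌ dormant form (K4 = 220, k4 = 4.3 × 10⁻⁴ s⁻¹)
    dissolved gas + target → over-reacted product (k5 = 0.13 M⁻¹ s⁻¹)

starting material 20 mM; gas phase 1.9 mM (held); time 30 min

- at the start none of the gas is dissolved
- run time (flask): 30 min

- target at 30 min, in percent of the starting material charged
- the change that raises the amount of target at 30 min, in percent of the starting material charged most ("none" if none brings more than 2 percentage points) (amber / grey / none)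
- amount of target at 30 min, in percent of the starting material charged, after grey

- amber: doubling the transfer coefficient of step 3, all else as stated
- grey: doubling the saturation concentration of gas phase, all else as stated

In this flask the transfer feeds [dissolved gas], while addition to starting material, the drain to the dormant form and, once target is present, over-reaction remove it. Setting feed equal to the first two losses, with starting material at its charge, gives a level of 1.36 mM. The approach takes about 1.57 min, which is shorter than the run, so I replace the curve by this level. Starting material then decays pseudo-first-order. I call the addition constant times level times time the gas exposure: 0.318. This way, 27.2% of the starting material reacts.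

The second way is a gas budget. At that level the transfer delivers 7.41 mM. Of this, 1.36 mM stays dissolved and 1.05 mM goes dormant, so the remainder, which addition and over-reaction share, is 25.0% of the charge. The two part, with the budget lower. Both cheat at the start: [dissolved gas] begins at nothing, so the exposure reads high and the delivery reads low. I keep the exposure, knowing it is a little high.

Target and isomer of the product relax with a half-life of 1.01 min, shorter than the run, so I give target 71.9% of the product pool. Over-reaction has the same constant as addition, so I charge it the exposure times a mean target of half its final value, which costs 3.11%. Target comes to 17.4%.

Grey doubles the level and the exposure, giving 26.1%, a gain of 8.7 percentage points. Amber raises the level to 1.58 mM, giving 19.3%, a gain of 2 points. I commit to grey.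

The forecast says 17.1%, grey and 26.5%, holding that “transfer is already close to keeping up”.

The flask gives 17.0%, and 26.2% after grey, which gains 9.2 points against 2.2 points for amber. In this flask [dissolved gas] reached 1.16 mM at 3.00 min and stood at 1.39 mM at 30.0 min, while addition left 74% of the starting material, against 72.8% from the exposure. Over-reacted product then stood at 2.89%. In the neighbour read at 80 min, the same level gives an exposure of 0.848, which leaves 42.8% of the starting material. That flask holds 42.4%.

The rate constants are invented; the rest is arithmetic.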